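**Retrosynthetic overview**

- Feature used: ring B carries oxygen on four adjacent carbons, C2' to C5'. C3' and C4' with their methoxy groups are the two enol ether carbons of dimethyl squarate, and C2' and C5' are its two carbonyl carbons.
- Ring C is cut at O1–C2 and C4–C4a: phloroglucinol supplies ring A and O1, and a methyl aroylacetate supplies C2, C3, C4 and ring B (thermal Mentzer condensation). The keto ester comes from 2',3',4',5'-tetramethoxyacetophenone and dimethyl carbonate.
- Ring B is cut at C5'–C6': the 2,3-dimethoxyhydroquinone with the masked acetyl group on C1' comes from a 4-alkenyl-4-hydroxycyclobutenone by 4π ring opening and 6π ring closure.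
- The cyclobutenone comes from dimethyl squarate and the α-lithiated ethylene ketal of methyl vinyl ketone, which supplies C1', C6', C2 and C3.
- Order of ring formation: ring B first (step 5), then ring C (step 9) closed onto ring A, which is bought intact.

Key step: step 5

Remark: compounds 2, 3, 7 and 8 each hold one stereocenter and are used as racemates; the target has no stereocenter.
Remark: dimethyl carbonate is treated as a reagent, although it supplies C4 of the target.
Assumption: 1-[2,4-bis(benzyloxy)-6-hydroxyphenyl]ethan-1-one, used only in one fallback, is taken as a purchased compound.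

**Route**

Step 1
Reactants: 1 methyl vinyl ketone (but-3-en-2-one)
Product: 2 3,4-dibromobutan-2-one (racemic)
Conditions: Br2, CH2Cl2, 0 °C
Reagents that add atoms: bromine, BrBr
Why: Electrophilic addition of bromine to the enone C=C (alkene bromination) is fast at 0 °C and leaves the ketone untouched; the new stereocenter forms as a racemate and is removed in step 3.

Step 2
Reactants: 2 3,4-dibromobutan-2-one
Product: 3 2-(1,2-dibromoethyl)-2-methyl-1,3-dioxolane (racemic)
Conditions: HOCH2CH2OH, p-TsOH·H2O (cat.), benzene, reflux, Dean–Stark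
Reagents that add atoms: ethane-1,2-diol, OCCO
Why: Acid-catalysed ketalization with azeotropic removal of water should be favoured by the electron-poor α-bromo ketone, and it masks the carbonyl group before base and organolithium are used.

Step 3
Reactants: 3 2-(1,2-dibromoethyl)-2-methyl-1,3-dioxolane
Product: 4 2-(1-bromoethenyl)-2-methyl-1,3-dioxolane
Conditions: KOtBu (1.1 equiv), THF, 0 °C
Reagents that add atoms: none
Why: E2 dehydrobromination; the hydrogen on the CHBr carbon is acidified by its bromine and by the two ketal oxygens on the neighbouring carbon, so the primary bromide should be lost to give the 1-bromoethenyl isomer, as is usual for vicinal dibromides next to an oxygenated carbon.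

Step 4
Reactants: 4 2-(1-bromoethenyl)-2-methyl-1,3-dioxolane; 5 dimethyl squarate (3,4-dimethoxycyclobut-3-ene-1,2-dione)
Product: 8 4-hydroxy-2,3-dimethoxy-4-[1-(2-methyl-1,3-dioxolan-2-yl)ethenyl]cyclobut-2-en-1-one (racemic), via vinyllithium 6 (not isolated), via lithium alkoxide 7 (not isolated)
Conditions: n-BuLi, THF, −78 °C; then 5, THF, −78 °C; aq. NH4Cl, −78 °C
Reagents that add atoms: none
Why: Bromine–lithium exchange of an α-bromovinyl ketal at −78 °C followed by kinetic 1,2-addition of the vinyllithium to one of the two equivalent carbonyl groups of the squarate ester gives the carbinol; its quaternary stereocenter forms as a racemate and is erased on aromatization.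

Step 5
Reactants: 8 4-hydroxy-2,3-dimethoxy-4-[1-(2-methyl-1,3-dioxolan-2-yl)ethenyl]cyclobut-2-en-1-one
Product: 11 2,3-dimethoxy-5-(2-methyl-1,3-dioxolan-2-yl)benzene-1,4-diol, via dienylketene 9 (not isolated), via cyclohexa-2,4-dienone 10 (not isolated)
Conditions: degassed p-xylene, 138 °C, argon; concentrated under argon and used crude
Reagents that add atoms: none
Why: On heating, the C1–C4 bond of the cyclobutenone opens in a thermal conrotatory 4π electrocyclic reaction to dienylketene 9, whose ketene carbon then bonds to the terminal methylene carbon in a thermal disrotatory 6π electrocyclization that forms C5'–C6' and closes ring B as dienone 10; enolization of 10 gives the hydroquinone. The closest known reaction is the thermal ring expansion of 4-alkenyl-4-hydroxycyclobutenones made from squarate esters (Moore rearrangement). The six-membered carbocycle is closed by a pericyclic 6π closure of a (Z)-dienylketene, no stereocenter is created, and the one stereocenter of 8 is lost. The step needs torquoselectivity in the ring opening: the electron-donating hydroxyl group on C4 should rotate outward, which turns the alkenyl group inward and cis to the ketene, the only geometry that can cyclize. Regiochemistry needs no control, because the positions of all four oxygens and of the ketal-bearing carbon follow from the connectivity of 8. Exclusion of oxygen should keep the electron-rich hydroquinone from oxidizing to the quinone, and the neutral medium should leave the dioxolane intact.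

Step 6
Reactants: 11 2,3-dimethoxy-5-(2-methyl-1,3-dioxolan-2-yl)benzene-1,4-diol
Product: 12 2-methyl-2-(2,3,4,5-tetramethoxyphenyl)-1,3-dioxolane
Conditions: MeI (excess), K2CO3, degassed acetone, reflux, argon
Reagents that add atoms: iodomethane, CI
Why: Williamson O-methylation of both phenoxides; the ketal is stable to base, and the exclusion of oxygen prevents oxidation of the hydroquinone anion before it is alkylated.

Step 7
Reactants: 12 2-methyl-2-(2,3,4,5-tetramethoxyphenyl)-1,3-dioxolane
Product: 13 1-(2,3,4,5-tetramethoxyphenyl)ethan-1-one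
Conditions: 1 M HCl, THF, 23 °C
Reagents that add atoms: water, O
Why: Acid-catalysed ketal hydrolysis should be fast because the oxocarbenium ion is benzylic to an electron-rich ring, while the aryl methyl ethers are inert to dilute acid.

Step 8
Reactants: 13 1-(2,3,4,5-tetramethoxyphenyl)ethan-1-one
Product: 15 methyl 3-oxo-3-(2,3,4,5-tetramethoxyphenyl)propanoate, via sodium enolate 14 (not isolated)
Conditions: NaH, (MeO)2CO, THF, reflux; then aq. HCl
Reagents that add atoms: dimethyl carbonate, COC(=O)OC
Why: Crossed Claisen condensation of the methyl ketone enolate with a carbonate that cannot enolize is driven to completion by deprotonation of the keto ester product to its sodium enolate.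

Step 9
Reactants: 15 methyl 3-oxo-3-(2,3,4,5-tetramethoxyphenyl)propanoate; 16 phloroglucinol (benzene-1,3,5-triol)
Product: 18 5,7-dihydroxy-2-(2,3,4,5-tetramethoxyphenyl)-4H-chromen-4-one (5,7-dihydroxy-2',3',4',5'-tetramethoxyflavone), via 1,3-diketone 17 (not isolated)
Conditions: neat melt, 240 °C, argon, no catalyst (oil bath or microwave heating)
Reagents that add atoms: none
Why: Mentzer pyrone synthesis: uncatalysed thermal C-acylation of phloroglucinol by the keto ester with loss of methanol, then attack of an ortho hydroxyl group on the aryl ketone and loss of water, should give the chromone and not the coumarin; the threefold symmetry of phloroglucinol allows one regioisomer only and leaves the 5- and 7-hydroxyl groups free.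

**Compound list**

1 | methyl vinyl ketone (but-3-en-2-one) | CC(=O)C=C | starting material
2 | 3,4-dibromobutan-2-one (racemic) | CC(=O)C(Br)CBr | intermediate
3 | 2-(1,2-dibromoethyl)-2-methyl-1,3-dioxolane (racemic) | CC1(C(Br)CBr)OCCO1 | intermediate
4 | 2-(1-bromoethenyl)-2-methyl-1,3-dioxolane | CC1(C(Br)=C)OCCO1 | intermediate
5 | dimethyl squarate (3,4-dimethoxycyclobut-3-ene-1,2-dione) | COC1=C(OC)C(=O)C1=O | starting material
6 | [1-(2-methyl-1,3-dioxolan-2-yl)ethenyl]lithium | [Li]C(=C)C1(C)OCCO1 | intermediate
7 | lithium 2,3-dimethoxy-1-[1-(2-methyl-1,3-dioxolan-2-yl)ethenyl]-4-oxocyclobut-2-en-1-olate (racemic) | [Li+].[O-]C1(C(=C)C2(C)OCCO2)C(OC)=C(OC)C1=O | intermediate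
8 | 4-hydroxy-2,3-dimethoxy-4-[1-(2-methyl-1,3-dioxolan-2-yl)ethenyl]cyclobut-2-en-1-one (racemic) | COC1=C(OC)C(O)(C(=C)C2(C)OCCO2)C1=O | intermediate
9 | (3Z)-4-hydroxy-2,3-dimethoxy-5-(2-methyl-1,3-dioxolan-2-yl)hexa-1,3,5-trien-1-one | O=C=C(OC)/C(OC)=C(/O)C(=C)C1(C)OCCO1 | intermediate
10 | 4-hydroxy-2,3-dimethoxy-5-(2-methyl-1,3-dioxolan-2-yl)cyclohexa-2,4-dien-1-one | O=C1CC(C2(C)OCCO2)=C(O)C(OC)=C1OC | intermediate
11 | 2,3-dimethoxy-5-(2-methyl-1,3-dioxolan-2-yl)benzene-1,4-diol | COc1c(O)cc(C2(C)OCCO2)c(O)c1OC | intermediate
12 | 2-methyl-2-(2,3,4,5-tetramethoxyphenyl)-1,3-dioxolane | COc1cc(C2(C)OCCO2)c(OC)c(OC)c1OC | intermediate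
13 | 1-(2,3,4,5-tetramethoxyphenyl)ethan-1-one | CC(=O)c1cc(OC)c(OC)c(OC)c1OC | intermediate
14 | sodium (Z)-enolate of methyl 3-oxo-3-(2,3,4,5-tetramethoxyphenyl)propanoate | [Na+].COC(=O)/C=C(\[O-])c1cc(OC)c(OC)c(OC)c1OC | intermediate
15 | methyl 3-oxo-3-(2,3,4,5-tetramethoxyphenyl)propanoate | COC(=O)CC(=O)c1cc(OC)c(OC)c(OC)c1OC | intermediate
16 | phloroglucinol (benzene-1,3,5-triol) | Oc1cc(O)cc(O)c1 | starting material
17 | 1-(2,3,4,5-tetramethoxyphenyl)-3-(2,4,6-trihydroxyphenyl)propane-1,3-dione | O=C(CC(=O)c1c(O)cc(O)cc1O)c1cc(OC)c(OC)c(OC)c1OC | intermediate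
18 | 5,7-dihydroxy-2-(2,3,4,5-tetramethoxyphenyl)-4H-chromen-4-one | COc1cc(-c2cc(=O)c3c(O)cc(O)cc3o2)c(OC)c(OC)c1OC | target

**Step count and risks**

Total step count: 9. Longest linear sequence: 9 steps (1 to 18); 5 and 16 are bought.

Steps most likely to fail:

1. Step 5. The hydroxyl group may rotate inward during ring opening, so that the ketene is trapped by its own hydroxyl group as a furanone. The very electron-rich hydroquinone may also be oxidized to the quinone during concentration. Fallback: the carbinol oxygen is capped as its methyl ether before heating.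
 - The fallback sets out from 4 and 5. Lithium alkoxide 7 is made as in step 4 and quenched at −78 °C with methyl triflate instead of NH4Cl. This should give 2,3,4-trimethoxy-4-[1-(2-methyl-1,3-dioxolan-2-yl)ethenyl]cyclobut-2-en-1-one F1 (racemic).
 - Heating F1 in degassed p-xylene at 138 °C should give 2,3,4-trimethoxy-5-(2-methyl-1,3-dioxolan-2-yl)phenol F2. F2 has no free para hydroxyl group and cannot form a quinone, and its ketene cannot lactonize.
 - Methylation of F2 with MeI and K2CO3 in acetone comes back to the route at 12.

2. Step 9. At 240 °C the keto ester may decompose before acyl transfer, or acyl transfer may compete with condensation in the coumarin sense. Fallback: ring C is built stepwise by a Baker–Venkataraman sequence on a benzyl-protected ring A.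
 - The fallback sets out from 13. Ortoleva–King reaction (I2, pyridine, 100 °C) should give 1-[2-oxo-2-(2,3,4,5-tetramethoxyphenyl)ethyl]pyridin-1-ium iodide F3.
 - Cleavage of F3 with aqueous NaOH at reflux, then HCl, should give 2,3,4,5-tetramethoxybenzoic acid F4.
 - Esterification of F4 with purchased 1-[2,4-bis(benzyloxy)-6-hydroxyphenyl]ethan-1-one (CC(=O)c1c(O)cc(OCc2ccccc2)cc1OCc1ccccc1) using EDC·HCl and DMAP in CH2Cl2 should give 2-acetyl-3,5-bis(benzyloxy)phenyl 2,3,4,5-tetramethoxybenzoate F5.
 - Baker–Venkataraman acyl shift (KOH, pyridine, 50 °C) should give 1-[2,4-bis(benzyloxy)-6-hydroxyphenyl]-3-(2,3,4,5-tetramethoxyphenyl)propane-1,3-dione F6.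
 - Cyclodehydration (catalytic H2SO4, AcOH, 100 °C) should give 5,7-bis(benzyloxy)-2-(2,3,4,5-tetramethoxyphenyl)-4H-chromen-4-one F7.
 - Hydrogenolysis of F7 (H2, Pd/C, EtOAc–MeOH) comes back to the route at 18.

3. Step 3. The base may remove a hydrogen from the CH2Br carbon and give the 2-bromoethenyl isomer, or a second elimination may give the alkyne. Fallback: the order of elimination and ketalization is reversed.
 - The fallback sets out from 2. Et3N in CH2Cl2 at 0 °C removes the acidic hydrogen next to the carbonyl group (E1cB) and should give only 3-bromobut-3-en-2-one F8.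
 - Ketalization of F8 with ethane-1,2-diol and catalytic p-TsOH (benzene, Dean–Stark) comes back to the route at 4.

**Further compounds**

F1 | step 5 | 2,3,4-trimethoxy-4-[1-(2-methyl-1,3-dioxolan-2-yl)ethenyl]cyclobut-2-en-1-one (racemic) | COC1=C(OC)C(OC)(C(=C)C2(C)OCCO2)C1=O
F2 | step 5 | 2,3,4-trimethoxy-5-(2-methyl-1,3-dioxolan-2-yl)phenol | COc1c(O)cc(C2(C)OCCO2)c(OC)c1OC
F3 | step 9 | 1-[2-oxo-2-(2,3,4,5-tetramethoxyphenyl)ethyl]pyridin-1-ium iodide | COc1cc(C(=O)C[n+]2ccccc2)c(OC)c(OC)c1OC.[I-]
F4 | step 9 | 2,3,4,5-tetramethoxybenzoic acid | COc1cc(C(=O)O)c(OC)c(OC)c1OC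
F5 | step 9 | 2-acetyl-3,5-bis(benzyloxy)phenyl 2,3,4,5-tetramethoxybenzoate | CC(=O)c1c(OCc2ccccc2)cc(OCc2ccccc2)cc1OC(=O)c1cc(OC)c(OC)c(OC)c1OC
F6 | step 9 | 1-[2,4-bis(benzyloxy)-6-hydroxyphenyl]-3-(2,3,4,5-tetramethoxyphenyl)propane-1,3-dione | O=C(CC(=O)c1cc(OC)c(OC)c(OC)c1OC)c1c(O)cc(OCc2ccccc2)cc1OCc1ccccc1
F7 | step 9 | 5,7-bis(benzyloxy)-2-(2,3,4,5-tetramethoxyphenyl)-4H-chromen-4-one | COc1cc(-c2cc(=O)c3c(OCc4ccccc4)cc(OCc4ccccc4)cc3o2)c(OC)c(OC)c1OC
F8 | step 3 | 3-bromobut-3-en-2-one | CC(=O)C(Br)=C
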